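**Plan**

- Retrosynthesis, last event first: the equatorial C9–Br/C10–Cl pair is traced back by a 1,2-interchange of the two halogens to its trans-diaxial isomer (C9–Cl/C10–Br), and that through bromohydrin and epoxide to a C9=C10 alkene.
- Ring B is then cut at C6–C7 and C10–C11 (Diels–Alder), and ring A at C5–C6 (bromonium-induced cyclization of an acyclic β-keto ester).
- Enabling feature: the spiro carbon C6 carries a one-carbon arm (C11) and is flanked by C1, which can be a carbonyl. Ring A as a 2-methylenecyclohexanone (C6=C11 conjugated with C1=O) is therefore a dienophile, and C7–C8–C9(CH3)–C10 of ring B is an isoprene unit. A silyl group on C10 is a helper that later moves the ring-B double bond from C8=C9 to C9=C10.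
- Forward order: ring A (steps 1–6), diene (steps 7–9), ring B and the spiro centre by cycloaddition (step 10), then desilylation, methylenation and halogenation of ring B (steps 11–16).
- Stereochemistry: C4 comes from a catalytic enantioselective bromochlorination carried through an enantiospecific bromonium cyclization. C6 comes from substrate-controlled facial selectivity in the cycloaddition. C9 and C10 come from face-selective epoxidation, trans-diaxial opening, retentive chlorination and the stereospecific diaxial-to-diequatorial halogen interchange.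

Key step: step 10

**Remarks**

- Locants used throughout (spiro[5.5]undecane): C1 = ring A carbon that bears the exocyclic CH2 (a carbonyl up to step 11), C2, C3, C4 (CHBr), C5 (CMe2), C6 (spiro), then ring B C7, C8, C9 (C–CH3), C10, C11. The target is (4R,6S,9S,10S).
- Assumption: in step 1 the enantiomer of the ligand that gives the (R)-bromochloride is used.
- Conformational premise: in every spiro compound, ring B is taken as a chair (half-chair for the alkene) with the quaternary C5 equatorial and C1 axial, because an axial C5 would point a methyl group across ring B.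

**Route**

Step 1
Reactants: 1 3-methylbut-2-en-1-ol
Product: 2 (R)-2-bromo-3-chloro-3-methylbutan-1-ol
Conditions: NBS, ClTi(OiPr)3, chiral tridentate Schiff-base amino-alcohol ligand (20 mol %), hexanes, −20 °C
Reagents that add atoms: N-bromosuccinimide O=C1CCC(=O)N1Br; chlorotitanium triisopropoxide CC(C)O[Ti](Cl)(OC(C)C)OC(C)C
Why: Catalytic enantioselective bromochlorination of an allylic alcohol, in which the chiral titanium alkoxide complex directs bromonium formation to one alkene face and delivers chloride anti to the tertiary carbon, so that the C–Br stereocentre (later C4) is set as R.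

Step 2
Reactants: 2 (R)-2-bromo-3-chloro-3-methylbutan-1-ol
Product: 3 (R)-2-bromo-3-chloro-3-methylbutyl trifluoromethanesulfonate
Conditions: Tf2O, 2,6-lutidine, CH2Cl2, −78 °C
Reagents that add atoms: trifluoromethanesulfonic anhydride O=S(=O)(OS(=O)(=O)C(F)(F)F)C(F)(F)F
Why: O-Sulfonylation of the primary alcohol at low temperature gives the triflate without touching the stereocentre.

Step 3
Reactants: 3 (R)-2-bromo-3-chloro-3-methylbutyl trifluoromethanesulfonate; 4 methyl 3-oxobutanoate
Product: 6 methyl (6R)-6-bromo-7-chloro-7-methyl-3-oxooctanoate, via acetoacetate dianion 5 (not isolated)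
Conditions: 4, NaH then n-BuLi, THF, 0 °C; then 3, −78 → −40 °C
Reagents that add atoms: none
Why: SN2 γ-alkylation of the acetoacetate dianion by the primary triflate at low temperature builds the C2–C3 bond while the adjacent C–Br stereocentre is not involved.

Step 4
Reactants: 6 methyl (6R)-6-bromo-7-chloro-7-methyl-3-oxooctanoate
Product: 8 methyl (3R)-3-bromo-2,2-dimethyl-6-oxocyclohexane-1-carboxylate, via bromonium ion 7 (not isolated)
Conditions: (CF3)2CHOH, 23 °C
Reagents that add atoms: none
Why: Solvolytic ionization of the tertiary chloride in the ionizing, non-nucleophilic solvent is assisted by the vicinal bromine and gives a configurationally defined bromonium ion, which the enol carbon of the β-keto ester opens at the tertiary carbon in a chair-like 6-endo halonium-induced cation–olefin cyclization that forms C5–C6 and carries the C–Br configuration over unchanged (Br equatorial).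

Step 5
Reactants: 8 methyl (3R)-3-bromo-2,2-dimethyl-6-oxocyclohexane-1-carboxylate
Product: 9 methyl (5R)-5-bromo-2-methoxy-6,6-dimethylcyclohex-1-ene-1-carboxylate
Conditions: NaH, DMF, 0 °C; then Me2SO4, 0 → 23 °C
Reagents that add atoms: dimethyl sulfate COS(=O)(=O)OC
Why: O-Alkylation of the β-keto ester enolate with a hard methylating agent in a polar aprotic solvent (C-alkylation would have to build a quaternary carbon beside CMe2) masks the ketone as an enol ether.

Step 6
Reactants: 9 methyl (5R)-5-bromo-2-methoxy-6,6-dimethylcyclohex-1-ene-1-carboxylate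
Product: 11 (4R)-4-bromo-3,3-dimethyl-2-methylidenecyclohexan-1-one, via allylic alcohol 10 (not isolated)
Conditions: iBu2AlH, CH2Cl2, −78 °C; then 1 M HCl, THF, 0 → 23 °C
Reagents that add atoms: water O
Why: 1,2-Reduction of the vinylogous carbonate ester to the allylic alcohol followed by acid-mediated enol ether hydrolysis with vinylogous loss of the hydroxyl group (addition–elimination) gives the α-methylene ketone.

Step 7
Reactants: 12 3-(trimethylsilyl)prop-2-yn-1-ol
Product: 14 (E)-2-methyl-3-(trimethylsilyl)prop-2-en-1-ol, via alkenylmagnesium chelate 13 (not isolated)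
Conditions: MeMgCl (3 equiv), CuI (10 mol %), THF, 0 → 23 °C; then aq. NH4Cl
Reagents that add atoms: methylmagnesium chloride C[Mg]Cl
Why: Copper-catalysed anti-carbomagnesiation of the propargylic alkoxide puts the methyl group on the carbinol-proximal carbon and magnesium on the silylated carbon in a five-membered chelate, so that protonation gives the E vinylsilane.

Step 8
Reactants: 14 (E)-2-methyl-3-(trimethylsilyl)prop-2-en-1-ol
Product: 15 (E)-2-methyl-3-(trimethylsilyl)prop-2-enal
Conditions: MnO2, CH2Cl2, 23 °C
Reagents that add atoms: none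
Why: Chemoselective MnO2 oxidation of the allylic alcohol gives the enal with the double-bond geometry retained.

Step 9
Reactants: 15 (E)-2-methyl-3-(trimethylsilyl)prop-2-enal
Product: 16 (E)-trimethyl(2-methylbuta-1,3-dien-1-yl)silane
Conditions: Ph3PCH3Br, n-BuLi, THF, 0 °C; then 15, 0 → 23 °C
Reagents that add atoms: methyltriphenylphosphonium bromide C[P+](c1ccccc1)(c1ccccc1)c1ccccc1.[Br-]
Why: Wittig methylenation of the aldehyde gives the diene with the E vinylsilane intact.

Step 10
Reactants: 11 (4R)-4-bromo-3,3-dimethyl-2-methylidenecyclohexan-1-one; 16 (E)-trimethyl(2-methylbuta-1,3-dien-1-yl)silane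
Product: 17 (4R,6R)-4-bromo-5,5,9-trimethyl-10-(trimethylsilyl)spiro[5.5]undec-8-en-1-one (both C10 epimers are usable)
Conditions: Me2AlCl (20 mol %), CH2Cl2, −78 → −20 °C
Reagents that add atoms: none
Why: Complexation of the C1 carbonyl by the Lewis acid lowers the LUMO of the exocyclic C6=C11 alkene, which undergoes a concerted, asynchronous [4+2] cycloaddition with the s-cis diene, joining C6 to C7 and C11 to the silylated terminus C10. The closest known reaction type is the Lewis-acid-promoted Diels–Alder spiroannulation of 3,3-dimethyl-2-methylenecyclohexanone with isoprene. Ring B closes by intermolecular cycloaddition in which both of its new bonds form in the same event and C6 becomes the spiro atom. C6 should be set by the substrate: in the ring A conformer with Br equatorial, the axial methyl of C5 shields the face of C6 that is cis to Br, so C7 enters trans to Br and C11 ends cis to it; C10 should form mainly endo, but its configuration is erased in step 11. The step needs the regiochemistry with C9 para to C6 and this facial selectivity: the 2-methyl group makes the silylated terminus the more nucleophilic end, which joins the unhindered C11 while the unsubstituted terminus goes to the crowded C6, and the facial bias is built into ring A.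

Step 11
Reactants: 17 (4R,6R)-4-bromo-5,5,9-trimethyl-10-(trimethylsilyl)spiro[5.5]undec-8-en-1-one
Product: 18 (4R,6R)-4-bromo-5,5,9-trimethylspiro[5.5]undec-9-en-1-one
Conditions: CF3CO2H (2 equiv), CH2Cl2, −20 → 0 °C
Reagents that add atoms: none
Why: Protodesilylation of the allylsilane (SE2' electrophilic substitution) adds the proton at C8 through the tertiary β-silyl cation at C9 and expels silicon, so the double bond ends up only at C9=C10 on the arm that carries C11 and the C10 stereocentre is erased.

Step 12
Reactants: 18 (4R,6R)-4-bromo-5,5,9-trimethylspiro[5.5]undec-9-en-1-one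
Product: 19 (4R,6S)-4-bromo-5,5,9-trimethyl-1-methylidenespiro[5.5]undec-9-ene
Conditions: Cp2TiMe2, toluene, 70 °C, dark
Reagents that add atoms: dimethyltitanocene C[Ti](C)(C1C=CC=C1)C1C=CC=C1
Why: Carbonyl methylenation by the titanium methylidene generated on heating Cp2TiMe2 (via an oxatitanacyclobutane) is non-basic and therefore suited to the hindered, enolizable ketone and the secondary bromide; no stereocentre is formed.

Step 13
Reactants: 19 (4R,6S)-4-bromo-5,5,9-trimethyl-1-methylidenespiro[5.5]undec-9-ene
Product: 20 (4R,6S,9R,10S)-4-bromo-9,10-epoxy-5,5,9-trimethyl-1-methylidenespiro[5.5]undecane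
Conditions: mCPBA, NaHCO3, CH2Cl2, −20 → 0 °C
Reagents that add atoms: 3-chloroperoxybenzoic acid O=C(OO)c1cccc(Cl)c1
Why: Prilezhaev epoxidation takes the trisubstituted ring-B alkene in preference to the 1,1-disubstituted, neopentyl-type exocyclic alkene and, with ring B held as a half-chair by equatorial C5, attacks the face anti to the axial C1, setting C9 (R) and C10 (S).

Step 14
Reactants: 20 (4R,6S,9R,10S)-4-bromo-9,10-epoxy-5,5,9-trimethyl-1-methylidenespiro[5.5]undecane
Product: 21 (4R,6S,9R,10R)-4,10-dibromo-5,5,9-trimethyl-1-methylidenespiro[5.5]undecan-9-ol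
Conditions: Li2NiBr4, THF, 0 → 23 °C
Reagents that add atoms: dilithium tetrabromonickelate [Li+].[Li+].[Ni+2].[Br-].[Br-].[Br-].[Br-]
Why: SN2 opening of the epoxide by bromide at the less substituted C10, which is also the trans-diaxial mode of opening, inverts C10 and leaves the C9–O bond untouched, giving axial bromide at C10 and axial tertiary hydroxyl at C9.

Step 15
Reactants: 21 (4R,6S,9R,10R)-4,10-dibromo-5,5,9-trimethyl-1-methylidenespiro[5.5]undecan-9-ol
Product: 23 (4R,6S,9R,10R)-4,10-dibromo-9-chloro-5,5,9-trimethyl-1-methylidenespiro[5.5]undecane, via bromonium ion 22 (not isolated)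
Conditions: Me2C=C(Cl)NMe2, CH2Cl2, 0 → 23 °C
Reagents that add atoms: 1-chloro-N,N,2-trimethylprop-1-en-1-amine CC(C)=C(Cl)N(C)C
Why: Deoxychlorination under neutral conditions: the alkoxyiminium derivative of the tertiary alcohol ionizes with participation of the antiperiplanar axial bromine, and chloride reopens the bromonium ion at the tertiary C9 in the trans-diaxial sense, so C9–Cl forms with net retention (neighbouring-group participation) and the bromine stays on C10.

Step 16
Reactants: 23 (4R,6S,9R,10R)-4,10-dibromo-9-chloro-5,5,9-trimethyl-1-methylidenespiro[5.5]undecane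
Product: 24 obtusane, (4R,6S,9S,10S)-4,9-dibromo-10-chloro-5,5,9-trimethyl-1-methylidenespiro[5.5]undecane
Conditions: MeCN, 80 °C
Reagents that add atoms: none
Why: Thermal dyotropic diaxial-to-diequatorial rearrangement of a vicinal trans-diaxial dihalide: chlorine shifts from C9 to C10 and bromine from C10 to C9, each on its own face and with inversion at both carbons, which delivers the equatorial tertiary bromide and equatorial secondary chloride and is driven by loss of the 1,3-diaxial contact between the C10 bromine and C1 and by the polar solvent.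

**Compound list**

1 | 3-methylbut-2-en-1-ol | CC(C)=CCO | starting material
2 | (R)-2-bromo-3-chloro-3-methylbutan-1-ol | OC[C@@H](Br)C(C)(C)Cl | intermediate
3 | (R)-2-bromo-3-chloro-3-methylbutyl trifluoromethanesulfonate | O=S(=O)(OC[C@@H](Br)C(C)(C)Cl)C(F)(F)F | intermediate
4 | methyl 3-oxobutanoate | COC(=O)CC(C)=O | starting material
5 | acetoacetate dianion, sodium lithium salt (not isolated) | [Na+].[Li+].[CH2-]C(=O)[CH-]C(=O)OC | intermediate
6 | methyl (6R)-6-bromo-7-chloro-7-methyl-3-oxooctanoate | COC(=O)CC(=O)CC[C@@H](Br)C(C)(C)Cl | intermediate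
7 | bromonium ion from 6, chloride salt (not isolated) | COC(=O)CC(=O)CC[C@@H]1C(C)(C)[Br+]1.[Cl-] | intermediate
8 | methyl (3R)-3-bromo-2,2-dimethyl-6-oxocyclohexane-1-carboxylate (C1 epimerizable) | COC(=O)C1C(=O)CC[C@@H](Br)C1(C)C | intermediate
9 | methyl (5R)-5-bromo-2-methoxy-6,6-dimethylcyclohex-1-ene-1-carboxylate | COC(=O)C1=C(OC)CC[C@@H](Br)C1(C)C | intermediate
10 | [(5R)-5-bromo-2-methoxy-6,6-dimethylcyclohex-1-en-1-yl]methanol (not isolated) | OCC1=C(OC)CC[C@@H](Br)C1(C)C | intermediate
11 | (4R)-4-bromo-3,3-dimethyl-2-methylidenecyclohexan-1-one | O=C1CC[C@@H](Br)C(C)(C)C1=C | intermediate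
12 | 3-(trimethylsilyl)prop-2-yn-1-ol | C[Si](C)(C)C#CCO | starting material
13 | cyclic alkenylmagnesium alkoxide (not isolated) | CC1=C([Si](C)(C)C)[Mg]OC1 | intermediate
14 | (E)-2-methyl-3-(trimethylsilyl)prop-2-en-1-ol | C[Si](C)(C)/C=C(\C)CO | intermediate
15 | (E)-2-methyl-3-(trimethylsilyl)prop-2-enal | C[Si](C)(C)/C=C(\C)C=O | intermediate
16 | (E)-trimethyl(2-methylbuta-1,3-dien-1-yl)silane | C[Si](C)(C)/C=C(\C)C=C | intermediate
17 | (4R,6R)-4-bromo-5,5,9-trimethyl-10-(trimethylsilyl)spiro[5.5]undec-8-en-1-one (C10 epimers) | O=C1CC[C@@H](Br)C(C)(C)[C@]12CC=C(C)C([Si](C)(C)C)C2 | intermediate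
18 | (4R,6R)-4-bromo-5,5,9-trimethylspiro[5.5]undec-9-en-1-one | O=C1CC[C@@H](Br)C(C)(C)[C@]12CCC(C)=CC2 | intermediate
19 | (4R,6S)-4-bromo-5,5,9-trimethyl-1-methylidenespiro[5.5]undec-9-ene | C=C1CC[C@@H](Br)C(C)(C)[C@]12CCC(C)=CC2 | intermediate
20 | (4R,6S,9R,10S)-4-bromo-9,10-epoxy-5,5,9-trimethyl-1-methylidenespiro[5.5]undecane | C=C1CC[C@@H](Br)C(C)(C)[C@]12CC[C@@]3(C)O[C@H]3C2 | intermediate
21 | (4R,6S,9R,10R)-4,10-dibromo-5,5,9-trimethyl-1-methylidenespiro[5.5]undecan-9-ol | C=C1CC[C@@H](Br)C(C)(C)[C@]12CC[C@@](C)(O)[C@H](Br)C2 | intermediate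
22 | C9,C10-bromonium ion on the ring-B face cis to C1, chloride salt (not isolated) | C=C1CC[C@@H](Br)C(C)(C)[C@]12CC[C@]3(C)[Br+][C@@H]3C2.[Cl-] | intermediate
23 | (4R,6S,9R,10R)-4,10-dibromo-9-chloro-5,5,9-trimethyl-1-methylidenespiro[5.5]undecane | C=C1CC[C@@H](Br)C(C)(C)[C@]12CC[C@@](C)(Cl)[C@H](Br)C2 | intermediate
24 | obtusane, (4R,6S,9S,10S)-4,9-dibromo-10-chloro-5,5,9-trimethyl-1-methylidenespiro[5.5]undecane | C=C1CC[C@@H](Br)C(C)(C)[C@]12CC[C@](C)(Br)[C@@H](Cl)C2 | target

**Count**

Total steps: 16. Longest linear sequence: 13 steps (steps 1–6 and 10–16); the diene branch (steps 7–9) joins at step 10.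

**Steps most likely to fail**

Step 10 (key cycloaddition). The vinylsilane diene may be consumed by the Lewis acid (desilylation, oligomerization), the cycloaddition at the doubly hindered C6 may be too slow, or the facial selectivity may erode. Fallback, setting out from 9 and returning at 18: ring B is built by a Michael–aldol annulation that forms the same two bonds in two stages. Reduction of 9 with iBu2AlH is stopped at the allylic alcohol 10, which is isolated and oxidized with MnO2 to (5R)-5-bromo-2-methoxy-6,6-dimethylcyclohex-1-ene-1-carbaldehyde F1. Aqueous HCl in THF should free (4R)-4-bromo-2-(hydroxymethylidene)-3,3-dimethylcyclohexan-1-one F2. Its Et3N-mediated Michael addition to but-3-en-2-one, again anti to the axial C5 methyl, should give (1S,3R)-3-bromo-2,2-dimethyl-6-oxo-1-(3-oxobutyl)cyclohexane-1-carbaldehyde F3. Aldol condensation on the aldehyde (pyrrolidine, AcOH) should close ring B as (4R,6R)-4-bromo-5,5-dimethylspiro[5.5]undec-10-ene-1,9-dione F4. Conjugate reduction with K[sBu3BH] and trapping of the C9–C10 enolate with PhNTf2 should give (4R,6R)-4-bromo-5,5-dimethyl-1-oxospiro[5.5]undec-9-en-9-yl trifluoromethanesulfonate F5, and Me2CuLi should replace the triflate by methyl to give 18.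

Step 16 (halogen interchange). The interchange may stop at an unfavourable equilibrium or be overtaken by loss of hydrogen halide at the temperature it needs. Fallback, setting out from 21 and returning at 24: the interchange is moved to a bromo–acyloxy pair and the chlorine is put on C10 afterwards. Acetylation of 21 (Ac2O, DMAP, Et3N, CH2Cl2) should give (4R,6S,9R,10R)-4,10-dibromo-5,5,9-trimethyl-1-methylidenespiro[5.5]undecan-9-yl acetate F6. Warming in MeCN should bring about the known diaxial-to-diequatorial rearrangement of a vicinal bromo ester, through the bridged acetoxonium ion, to (4R,6S,9S,10S)-4,9-dibromo-5,5,9-trimethyl-1-methylidenespiro[5.5]undecan-10-yl acetate F7. Reductive removal of the acetate with iBu2AlH at −78 °C should give (4R,6S,9S,10S)-4,9-dibromo-5,5,9-trimethyl-1-methylidenespiro[5.5]undecan-10-ol F8. SOCl2 in 1,4-dioxane (internal return of the chlorosulfite, retention) should then give 24.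

Step 15 (tertiary alcohol to chloride). The cationic intermediate may lose a proton (elimination to allylic bromides) instead of taking up chloride.

**Further compounds**

F1 | step 10 | (5R)-5-bromo-2-methoxy-6,6-dimethylcyclohex-1-ene-1-carbaldehyde | O=CC1=C(OC)CC[C@@H](Br)C1(C)C
F2 | step 10 | (4R)-4-bromo-2-(hydroxymethylidene)-3,3-dimethylcyclohexan-1-one | O=C1CC[C@@H](Br)C(C)(C)C1=CO
F3 | step 10 | (1S,3R)-3-bromo-2,2-dimethyl-6-oxo-1-(3-oxobutyl)cyclohexane-1-carbaldehyde | O=C1CC[C@@H](Br)C(C)(C)[C@]1(C=O)CCC(C)=O
F4 | step 10 | (4R,6R)-4-bromo-5,5-dimethylspiro[5.5]undec-10-ene-1,9-dione | O=C1CC[C@@H](Br)C(C)(C)[C@]12CCC(=O)C=C2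
F5 | step 10 | (4R,6R)-4-bromo-5,5-dimethyl-1-oxospiro[5.5]undec-9-en-9-yl trifluoromethanesulfonate | O=C1CC[C@@H](Br)C(C)(C)[C@]12CCC(OS(=O)(=O)C(F)(F)F)=CC2
F6 | step 16 | (4R,6S,9R,10R)-4,10-dibromo-5,5,9-trimethyl-1-methylidenespiro[5.5]undecan-9-yl acetate | C=C1CC[C@@H](Br)C(C)(C)[C@]12CC[C@@](C)(OC(C)=O)[C@H](Br)C2
F7 | step 16 | (4R,6S,9S,10S)-4,9-dibromo-5,5,9-trimethyl-1-methylidenespiro[5.5]undecan-10-yl acetate | C=C1CC[C@@H](Br)C(C)(C)[C@]12CC[C@](C)(Br)[C@@H](OC(C)=O)C2
F8 | step 16 | (4R,6S,9S,10S)-4,9-dibromo-5,5,9-trimethyl-1-methylidenespiro[5.5]undecan-10-ol | C=C1CC[C@@H](Br)C(C)(C)[C@]12CC[C@](C)(Br)[C@@H](O)C2
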